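Numbering used throughout: spiro carbon C1; ring B C1–C2H2–C3H–C4H–C5(CH3)(OH)–C6H2; ring C C3–C9(CH3)(OH)–C8H2–C7H2–C4; ring A C1–C10(=O)–C11(prenyl)2–C12(OH)=C13(acyl)–C14(=O).

## Analysis of the target

The target is a spiro compound. Ring A is an enolised 2-acylcyclohexane-1,3,5-trione with two prenyl groups on C11 and a 3-methylbutanoyl group on C13. It shares C1 with ring B, a cyclohexane that is trans-fused along C3–C4 to the cyclopentane ring C.

There are five stereocentres: C1 (S), C3 (S), C4 (R), C5 (S) and C9 (R). H-3 and H-4 are trans, the C9 hydroxyl is cis to the C2 methylene on C3, and the C5 hydroxyl is axial on ring B on the same face as C14, which is axial on C1. C1 is stereogenic only because its two carbonyl arms differ further out (C10 leads to the diprenylated C11, C14 to the acylated C13), so its configuration is in effect a question of regiochemistry when ring A is assembled.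

Sensitive features are the acidic β-triketone enol (oxygen versus carbon alkylation, retro-Claisen cleavage), two tertiary alcohols that can eliminate, a C5 hydroxyl held directly over C14, and prenyl alkenes that are oxidisable, hydrogenable and acid-labile. The difficulties are the quaternary spiro centre between two carbonyl groups, two tertiary carbinols of defined configuration on a trans-hydrindane, and the need to create absolute configuration from open-chain material.

The plan rests on one relationship in ring C: the tertiary methyl carbinol C9 stands cis to the one-carbon arm C2 on the adjacent C3. This is the syn-aldol pattern of an ester enolate at C3 (ester carbon C2) and a methyl ketone at C9. Since that enolate can be generated by hydride addition to C4 of an enoate, ring C and the C3/C9 pair can be made in one catalytic, enantioselective step from an acyclic keto enoate.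

## Retrosynthetic reasoning

**25 from 24 from 23.** The silyl ether on O–C9 is removed last, and before that the two C11–C(prenyl) bonds are cut. The prenyl alkenes go first in the retrosynthetic direction because they would not survive the hydrogenolysis and the one-electron oxidation used earlier. In 23, C11 is the only carbon of ring A that still carries hydrogen, so a twofold carbon alkylation of its polyanion has only one place to go.

**23 from 20 and 21.** Ring A is opened at C10–C11 and C13–C14. This places C11, C12, C13 and the whole acyl chain in the commercial dione 21. It also reduces the configuration at C1 to a difference that already exists in 20: C10 is an activated, equatorial acyl imidazole and C14 is an axial lactone carbonyl tied to O–C5. The forward reaction must acylate the terminal carbon of the dianion of 21 at C10 first (giving 22) and then let C13 open the lactone at C14. The same event frees the C5 hydroxyl.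

**20 from 19 from 18.** The C10 carboxyl must be unmasked beside the lactone. A benzyl ester allows this by hydrogenolysis, which is why dibenzyl malonate 16 is used. Hydrolysis of a simple alkyl ester would not distinguish it from the lactone.

**18 from 17.** The C1–C6 bond and the O–C5 bond are cut together. Forward, a malonyl radical at C1 adds to C6 of the isopropenyl group and the oxidised C5 centre is captured by one ester. This builds ring B, the quaternary C1 and the tertiary C5–O bond at once. Both new stereocentres are dictated by the trans arrangement at C3/C4, because in the chair of ring B only the axial ester can reach C5, and only from the axial face.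

**17 from 15 and 16; 15 from 14 from 13.** C1–C2 is cut as a malonate alkylation. C2 is the former ester carbon, taken through alcohol 14 to iodide 15. The alkene of 13 is installed before the ester is reduced, because a hydride reagent would not tell the ester from the methyl ketone of 12.

**13 from 12 from 11 from 10 from 9 from 8.** The C5=C6 alkene comes from the C5 acetyl group of 12 by methylenation. The acetyl group also makes C4 epimerisable, so the trans arrangement of the C3 and C4 substituents can be secured by equilibration (11 to 12) whatever the kinetic outcome at C4 was. The ketone 10 comes from carbinol 9, and that from silyl ether 8. The C9 hydroxyl is capped as its triethylsilyl ether (10 to 11) to shut off retro-aldol cleavage and, later, attack of O–C9 on the C10 acyl group.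

**8 from 7 (key disconnection).** The C3–C9 bond is cut. Forward, hydride addition to C4 of the enoate 7 generates the C3 enolate, which closes ring C onto the C9 ketone and sets C3 and C9 with hydroxyl and ester cis. The gain is one ring, one skeletal bond and the two stereocentres that define the absolute configuration of everything that follows.

**7 from 6 from 3 and 4 (through 5); 3 from 2 from 1.** The C4–C7 bond is cut as a syn carbometalation of ynoate 3 by the organocopper reagent derived from Grignard reagent 5 (made from bromide 4). This fixes the enoate geometry with the ester cis to the silyloxyethyl group. The carbinol carbon of 1 becomes C5. A single enantiomer, (R)-1, is used: with a racemic carbinol the two substrate enantiomers would meet the chiral catalyst differently, and once the carbinol is oxidised any ring of the opposite sense would become the enantiomer. With (R)-1 such material stays a separable diastereomer.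

## Alternatives that were turned down

**Alternative 1:** enzymatic diprenylation of a symmetric trione.
- **Disconnection:** the two C11–C(prenyl) bonds, made at the very end on a ring A without the acyl group.
- **Forward key step:** an aromatic prenyltransferase and its diphosphate donor transfer two prenyl groups to one of the two ring methylenes of the symmetric spiro trione A1, giving A2 (the target lacking its 3-methylbutanoyl group). C-acylation at C13 would follow.
- **For:** in A1, C11 and C13 are equivalent by constitution and C1 is not a stereocentre. Ring A could be built without telling C10 from C14, and the late stage would need no protecting groups. On this point it is stronger than the chosen route, which needs a lactone and an acyl imidazole to differentiate the two carbonyl groups.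
- **Against:** the differentiation is handed to an enzyme whose normal substrates are planar acylphloroglucinols. A1 is neither aromatic nor acylated. Its two methylenes differ only through the remote centres of ring B. The mechanism (attack of an enolate on an allyl cation) does not predict which methylene reacts, or that exactly two groups enter at one carbon. The final C13 acylation must also beat O-acylation, and the carbocyclic core is left unaddressed.
- **Comparison:** the chosen strategy is longer at the end but fixes C1 by ground-state geometry and needs no biocatalyst development.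

**Alternative 2:** manganese radical closure as the central event.
- **Disconnection:** C1–C6 and O–C5.
- **Forward key step:** a one-electron manganese oxidant converts the malonate A3 into the bridged lactone methyl ester A4.
- **For:** it gives the largest gain per step of any option: ring B, the lactone, the quaternary C1 and the C5–O bond, with two stereocentres relayed from C3/C4. The chosen route uses the same reaction type in step 14.
- **Against:** A3 already contains C3, C4 and C9 in enantiopure form, and the radical step cannot create them. The question of absolute configuration and of the cis C9/C3 relationship is only moved back. The methyl ester of A4 is also hard to cleave beside the lactone.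
- **Comparison:** on bond economy in a single step this alternative is stronger. The chosen strategy supplies the enantiopure ring C that it presupposes, and then borrows the cyclisation with benzyl esters.

**Alternative 3:** lactone-templated double Claisen condensation as the central event.
- **Disconnection:** C10–C11 and C13–C14.
- **Forward key step:** a β-diketone dianion is acylated at its terminal carbon by an activated C10 acyl group, and the C13 carbanion then opens the lactone, giving A5 (identical with 23).
- **For:** it is the most convergent option. All remaining carbons of ring A and the acyl chain arrive in one operation, and the configuration at C1 is read off the lactone. The chosen route uses it in step 17.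
- **Against:** it says nothing about the origin of the lactone with its four stereocentres. It is a late, substrate-specific step that depends on chemoselection between two acyl groups on one quaternary carbon, and a failure there would give the C1 epimer.
- **Comparison:** it is as strong as the chosen strategy on convergence. The chosen strategy adds catalytic control of absolute configuration at the start, where a failure costs little material.

Key step: step 5

Assumption (sense of induction in step 5): (R)-1 and (S)-DTBM-SEGPHOS are written as the matched pair. The substrate's own bias is derived from allylic 1,3-strain (hydride enters anti to the silyloxy group, which gives the target configuration at C4); should the ligand oppose it, its enantiomer is used with no other change.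

Assumption (tautomers): the β-triketones 23, 24 and 25 are drawn as one enol form; they are expected to be equilibrating enol tautomers, which affects no stereocentre.

## Route

Step 1
Reactants: 1 (2R)-but-3-yn-2-ol
Product: 2 tert-butyl{[(2R)-but-3-yn-2-yl]oxy}dimethylsilane
Conditions: TBSCl, imidazole, DMF, rt
Reagents that add atoms: tert-butyldimethylsilyl chloride, CC(C)(C)[Si](C)(C)Cl
Why: Standard silyl ether formation on a secondary propargylic alcohol; the stereocentre is not involved, and the bulky, non-coordinating silyl ether later serves as the face-shielding group in step 5.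

Step 2
Reactants: 2 tert-butyl{[(2R)-but-3-yn-2-yl]oxy}dimethylsilane
Product: 3 methyl (4R)-4-{[tert-butyl(dimethyl)silyl]oxy}pent-2-ynoate
Conditions: n-BuLi, THF, −78 °C; ClCO2Me, −78 to 0 °C
Reagents that add atoms: methyl chloroformate, COC(=O)Cl
Why: Deprotonation of the terminal alkyne and acylation of the lithium acetylide by the chloroformate; the carbon introduced here is C2.

Step 3
Reactants: 3 methyl (4R)-4-{[tert-butyl(dimethyl)silyl]oxy}pent-2-ynoate; 4 2-(2-bromoethyl)-2-methyl-1,3-dioxolane
Product: 6 methyl (2Z)-3-[(1R)-1-{[tert-butyl(dimethyl)silyl]oxy}ethyl]-5-(2-methyl-1,3-dioxolan-2-yl)pent-2-enoate, via Grignard reagent 5 (not isolated)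
Conditions: 4, Mg, THF, 25 °C; CuBr·SMe2, THF, −78 °C; then 3, −78 °C; sat. aq. NH4Cl at −78 °C
Reagents that add atoms: none
Why: Syn carbocupration of an ynoate by the organocopper reagent made from 5 forms C4–C7 with carbon and copper on the same side. Protonation of the alkenylcopper at −78 °C, before it can isomerise through the allenolate, leaves the ester cis to the silyloxyethyl group, i.e. the (2Z) enoate.

Step 4
Reactants: 6 methyl (2Z)-3-[(1R)-1-{[tert-butyl(dimethyl)silyl]oxy}ethyl]-5-(2-methyl-1,3-dioxolan-2-yl)pent-2-enoate
Product: 7 methyl (2Z)-3-[(1R)-1-{[tert-butyl(dimethyl)silyl]oxy}ethyl]-6-oxohept-2-enoate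
Conditions: PPTS, acetone/H2O, rt to 40 °C
Reagents that add atoms: water, O
Why: Acid-catalysed hydrolysis of the dioxolane of an unhindered dialkyl ketone under conditions that a secondary tert-butyldimethylsilyl ether tolerates. The silyl ether must stay, since the free Z-γ-hydroxy enoate would close to a butenolide.

Step 5
Reactants: 7 methyl (2Z)-3-[(1R)-1-{[tert-butyl(dimethyl)silyl]oxy}ethyl]-6-oxohept-2-enoate
Product: 8 methyl (1S,2R)-5-[(1R)-1-{[tert-butyl(dimethyl)silyl]oxy}ethyl]-2-hydroxy-2-methylcyclopentane-1-carboxylate (hydroxyl and ester cis; ring carbon 5 not relied on; 5R expected to prevail)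
Conditions: Cu(OAc)2·H2O (5 mol %), (S)-DTBM-SEGPHOS (5 mol %), (EtO)2MeSiH (2 equiv), toluene, 0 °C to rt; then 1 M aq. HCl, THF, 0 °C, brief; chromatography
Reagents that add atoms: none
Why: Cu(OAc)2 and the silane give a bisphosphine-bound monovalent copper hydride that delivers hydride to C4 of the enoate; the closest known reaction type is the copper hydride reductive aldol cyclisation of keto enoates and keto enones, β,β-disubstituted ones included. The copper enolate at C3 then adds to the tethered methyl ketone through a closed, chair-like six-membered transition state in which copper bridges both oxygens; this forms C3–C9 and closes ring C in a 5-exo-trig mode. Because both oxygens stay on copper, the C9 hydroxyl and the ester emerge cis and the C9 methyl trans to the ester. The face of hydride delivery at C4 is set by the ligand together with the (R)-silyloxy centre: allylic 1,3-strain against the cis ester holds the carbinol hydrogen in the alkene plane, so hydride enters anti to the silyloxy group. The absolute sense at C3 and C9 follows from the chiral copper enolate and from allylic strain in the enolate, which places the new bond trans to the C4 substituent; ring of the opposite sense is a diastereomer because of the fixed carbinol and is removed here. C4 itself is not relied on, since it is equilibrated in step 9. The step needs chemoselectivity for conjugate reduction over 1,2-reduction of the ketone; the ester-activated Z-enoate carrying an inductively withdrawing γ-silyloxy group is opposed only by a dialkyl ketone, the least reactive ketone class toward copper hydride, and intramolecular capture of the enolate outruns its silylation. σ-Bond metathesis of the copper aldolate with the silane turns the catalyst over, and the labile silyl ether is hydrolysed on work-up.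

Step 6
Reactants: 8 methyl (1S,2R)-5-[(1R)-1-{[tert-butyl(dimethyl)silyl]oxy}ethyl]-2-hydroxy-2-methylcyclopentane-1-carboxylate
Product: 9 methyl (1S,2R)-2-hydroxy-5-[(1R)-1-hydroxyethyl]-2-methylcyclopentane-1-carboxylate
Conditions: HF·pyridine, THF, 0 °C to rt
Reagents that add atoms: none
Why: Fluoride cleavage of the secondary silyl ether under weakly acidic conditions that cause neither retro-aldol cleavage nor elimination of the β-hydroxy ester. The trans-disposed carbinol arm cannot lactonise onto the ester (it would need a trans-fused bicyclo[3.3.0] system), but a cis portion could, so 9 is oxidised without storage.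

Step 7
Reactants: 9 methyl (1S,2R)-2-hydroxy-5-[(1R)-1-hydroxyethyl]-2-methylcyclopentane-1-carboxylate
Product: 10 methyl (1S,2R)-5-acetyl-2-hydroxy-2-methylcyclopentane-1-carboxylate
Conditions: Dess–Martin periodinane, NaHCO3, CH2Cl2, 0 °C to rt
Reagents that add atoms: none
Why: Dess–Martin oxidation of the secondary alcohol; the tertiary C9 hydroxyl cannot be oxidised and the buffered, non-basic medium avoids retro-aldol cleavage. The carbinol stereocentre, having done its work in step 5, is erased and becomes the C5 carbonyl.

Step 8
Reactants: 10 methyl (1S,2R)-5-acetyl-2-hydroxy-2-methylcyclopentane-1-carboxylate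
Product: 11 methyl (1S,2R)-5-acetyl-2-methyl-2-[(triethylsilyl)oxy]cyclopentane-1-carboxylate
Conditions: Et3SiOTf, 2,6-lutidine, CH2Cl2, −78 °C
Reagents that add atoms: triethylsilyl trifluoromethanesulfonate, CC[Si](CC)(CC)OS(=O)(=O)C(F)(F)F
Why: Silylation of a tertiary alcohol by a silyl triflate with a hindered pyridine base at a temperature where the methyl ketone is not converted into an enol silane. The ether blocks retro-aldol cleavage and later attack of O–C9 on acyl groups.

Step 9
Reactants: 11 methyl (1S,2R)-5-acetyl-2-methyl-2-[(triethylsilyl)oxy]cyclopentane-1-carboxylate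
Product: 12 methyl (1S,2R,5R)-5-acetyl-2-methyl-2-[(triethylsilyl)oxy]cyclopentane-1-carboxylate
Conditions: K2CO3, MeOH, rt
Reagents that add atoms: none
Why: Base-mediated equilibration at C4, the only stereocentre α to the ketone: the acetyl group settles trans to the ester on C3, the more stable arrangement on the cyclopentane, which fixes C4 as in the target. C3 (ester α-carbon, far less acidic) and the silylated C9 are not affected, and the methyl ester is degenerate toward methanolysis.

Step 10
Reactants: 12 methyl (1S,2R,5R)-5-acetyl-2-methyl-2-[(triethylsilyl)oxy]cyclopentane-1-carboxylate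
Product: 13 methyl (1S,2R,5R)-2-methyl-5-(prop-1-en-2-yl)-2-[(triethylsilyl)oxy]cyclopentane-1-carboxylate
Conditions: CH3PPh3Br, KOtBu, THF, 0 °C to rt
Reagents that add atoms: methyltriphenylphosphonium bromide, C[P+](c1ccccc1)(c1ccccc1)c1ccccc1.[Br-]
Why: Wittig methylenation of the methyl ketone; the ester is inert to the non-stabilised ylide, and C4 already has its thermodynamic configuration, so the basic medium cannot degrade it. The new methylene carbon is C6.

Step 11
Reactants: 13 methyl (1S,2R,5R)-2-methyl-5-(prop-1-en-2-yl)-2-[(triethylsilyl)oxy]cyclopentane-1-carboxylate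
Product: 14 [(1R,2R,5R)-2-methyl-5-(prop-1-en-2-yl)-2-[(triethylsilyl)oxy]cyclopentyl]methanol
Conditions: iBu2AlH (2.5 equiv), CH2Cl2, −78 to 0 °C; aq. sodium potassium tartrate
Reagents that add atoms: none
Why: Aluminium hydride reduction of the ester to the primary alcohol; the alkene and the tertiary silyl ether are inert. Placed after step 10, it needs no distinction between ester and ketone.

Step 12
Reactants: 14 [(1R,2R,5R)-2-methyl-5-(prop-1-en-2-yl)-2-[(triethylsilyl)oxy]cyclopentyl]methanol
Product: 15 triethyl{[(1R,2S,3R)-2-(iodomethyl)-1-methyl-3-(prop-1-en-2-yl)cyclopentyl]oxy}silane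
Conditions: I2, PPh3, imidazole, CH2Cl2, 0 °C to rt
Reagents that add atoms: iodine, II
Why: Appel-type iodination: the alcohol is activated as an alkoxyphosphonium ion and displaced by iodide in an SN2 step, under buffered conditions that spare the silyl ether and the alkene.

Step 13
Reactants: 15 triethyl{[(1R,2S,3R)-2-(iodomethyl)-1-methyl-3-(prop-1-en-2-yl)cyclopentyl]oxy}silane; 16 dibenzyl propanedioate (dibenzyl malonate)
Product: 17 dibenzyl 2-{[(1S,2R,5R)-2-methyl-5-(prop-1-en-2-yl)-2-[(triethylsilyl)oxy]cyclopentyl]methyl}propanedioate
Conditions: 16 (2 equiv), NaH, THF/DMF, 0 to 60 °C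
Reagents that add atoms: none
Why: SN2 alkylation of the sodium enolate of the malonate by the primary iodide forms C1–C2; β-branching slows the substitution, hence the dipolar solvent and warming, and excess malonate suppresses double alkylation.

Step 14
Reactants: 17 dibenzyl 2-{[(1S,2R,5R)-2-methyl-5-(prop-1-en-2-yl)-2-[(triethylsilyl)oxy]cyclopentyl]methyl}propanedioate
Product: 18 benzyl (1S,2R,5R,6S,8S)-1,5-dimethyl-9-oxo-5-[(triethylsilyl)oxy]-10-oxatricyclo[6.2.1.0^2,6]undecane-8-carboxylate (ring B closed; lactone from axial C14 to O–C5; C10 as equatorial benzyl ester)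
Conditions: Mn(OAc)3·2H2O (2.2 equiv), AcOH, 60 °C
Reagents that add atoms: none
Why: Oxidative radical cyclisation by trivalent manganese: the manganese enolate of the malonate gives the C1 radical, which adds 6-endo to C6 of the 1,1-disubstituted alkene (the 5-exo mode would need a trans-fused bicyclo[3.3.0]octane and a new quaternary carbon). The tertiary C5 radical is oxidised by the second equivalent to the cation, which an ester carbonyl captures with loss of its benzyl group as benzyl acetate. In the chair of the trans-fused ring B only the axial ester reaches C5, and only from the axial face, so C5–O and C14 come out syn and C1 and C5 are set together from C3/C4.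

Step 15
Reactants: 18 benzyl (1S,2R,5R,6S,8S)-1,5-dimethyl-9-oxo-5-[(triethylsilyl)oxy]-10-oxatricyclo[6.2.1.0^2,6]undecane-8-carboxylate
Product: 19 (1S,2R,5R,6S,8S)-1,5-dimethyl-9-oxo-5-[(triethylsilyl)oxy]-10-oxatricyclo[6.2.1.0^2,6]undecane-8-carboxylic acid
Conditions: H2 (1 atm), Pd/C, EtOAc, rt
Reagents that add atoms: none
Why: Hydrogenolysis of the benzyl ester; no alkene is present at this stage and lactone and silyl ether are inert, so the C10 carboxyl is freed selectively.

Step 16
Reactants: 19 (1S,2R,5R,6S,8S)-1,5-dimethyl-9-oxo-5-[(triethylsilyl)oxy]-10-oxatricyclo[6.2.1.0^2,6]undecane-8-carboxylic acid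
Product: 20 (1S,2R,5R,6S,8S)-8-(1H-imidazole-1-carbonyl)-1,5-dimethyl-5-[(triethylsilyl)oxy]-10-oxatricyclo[6.2.1.0^2,6]undecan-9-one
Conditions: 1,1'-carbonyldiimidazole, THF, rt; used crude
Reagents that add atoms: 1,1'-carbonyldiimidazole, O=C(n1ccnc1)n1ccnc1
Why: Activation of the acid as its acyl imidazole with loss of CO2 and imidazole. This makes C10 a better acylating agent than the lactone carbonyl C14, which is the basis of the regiochemistry of step 17.

Step 17
Reactants: 20 (1S,2R,5R,6S,8S)-8-(1H-imidazole-1-carbonyl)-1,5-dimethyl-5-[(triethylsilyl)oxy]-10-oxatricyclo[6.2.1.0^2,6]undecan-9-one; 21 6-methylheptane-2,4-dione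
Product: 23 spiro triketone with ring A closed (13-(3-methylbutanoyl); C11 unsubstituted; C5 hydroxyl free; C9 triethylsilyl ether; 1S,3S,4R,5S,9R), via triketone lactone 22 (not isolated)
Conditions: 21 (2.2 equiv), LiN(iPr)2 (4.4 equiv), THF, −78 to 0 °C; 20, −78 °C to rt, then 40 °C; 1 M aq. HCl
Reagents that add atoms: none
Why: Acylation of a β-diketone dianion at its terminal, methyl-derived carbon by the acyl imidazole forms C10–C11 and gives 22. Its doubly stabilised C13 carbanion then attacks the lactone carbonyl C14 in a 6-exo-trig Claisen (Dieckmann-type) closure of ring A, expelling the C5 alkoxide and driven by formation of the β-triketone enolate. Since C11 bonds to the activated equatorial C10 and C13 to the axial lactone carbonyl, C1 has the configuration of the target.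

Step 18
Reactants: 23 spiro triketone (C11 unsubstituted; C9 triethylsilyl ether)
Product: 24 C9 triethylsilyl ether of the target (11,11-diprenyl; 1S,3S,4R,5S,9R)
Conditions: LiN(iPr)2 (3.2 equiv), THF, −78 to 0 °C; prenyl bromide (1.1 equiv); then LiN(iPr)2 (1.2 equiv), prenyl bromide (1.3 equiv), 0 °C to rt; aq. NH4Cl
Reagents that add atoms: 1-bromo-3-methylbut-2-ene (prenyl bromide), CC(C)=CCBr
Why: Carbon alkylation of the polyanion of a cyclic β-triketone: once the acidic C13 enol and the C5 hydroxyl are ionised, the next carbon acid is C11, the only ring carbon still bearing hydrogen. Its carbanion is the least stabilised and most nucleophilic site, so both prenyl groups enter there by SN2. The fully substituted C13 and the hindered tertiary alkoxide do not compete, and no stereocentre is touched.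

Step 19
Reactants: 24 C9 triethylsilyl ether of the target
Product: 25 the target CNP0198642.2 (1S,3S,4R,5S,9R)
Conditions: HF·pyridine, pyridine, THF, 0 °C to rt
Reagents that add atoms: none
Why: Fluoride cleavage of the tertiary triethylsilyl ether in a buffered medium too mild to protonate the prenyl alkenes or to dehydrate the tertiary alcohols.

## Compound list

1 | (2R)-but-3-yn-2-ol | C[C@@H](O)C#C | starting material
2 | tert-butyl{[(2R)-but-3-yn-2-yl]oxy}dimethylsilane | C[C@@H](O[Si](C)(C)C(C)(C)C)C#C | intermediate
3 | methyl (4R)-4-{[tert-butyl(dimethyl)silyl]oxy}pent-2-ynoate | C[C@@H](O[Si](C)(C)C(C)(C)C)C#CC(=O)OC | intermediate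
4 | 2-(2-bromoethyl)-2-methyl-1,3-dioxolane | CC1(CCBr)OCCO1 | starting material
5 | [2-(2-methyl-1,3-dioxolan-2-yl)ethyl]magnesium bromide | CC1(CC[Mg]Br)OCCO1 | intermediate (not isolated)
6 | methyl (2Z)-3-[(1R)-1-{[tert-butyl(dimethyl)silyl]oxy}ethyl]-5-(2-methyl-1,3-dioxolan-2-yl)pent-2-enoate | COC(=O)/C=C(\[C@@H](C)O[Si](C)(C)C(C)(C)C)CCC1(C)OCCO1 | intermediate
7 | methyl (2Z)-3-[(1R)-1-{[tert-butyl(dimethyl)silyl]oxy}ethyl]-6-oxohept-2-enoate | COC(=O)/C=C(\[C@@H](C)O[Si](C)(C)C(C)(C)C)CCC(C)=O | intermediate
8 | methyl (1S,2R)-5-[(1R)-1-{[tert-butyl(dimethyl)silyl]oxy}ethyl]-2-hydroxy-2-methylcyclopentane-1-carboxylate (ring carbon 5 open, 5R expected) | COC(=O)[C@H]1C(CC[C@@]1(C)O)[C@@H](C)O[Si](C)(C)C(C)(C)C | intermediate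
9 | methyl (1S,2R)-2-hydroxy-5-[(1R)-1-hydroxyethyl]-2-methylcyclopentane-1-carboxylate (ring carbon 5 open) | COC(=O)[C@H]1C(CC[C@@]1(C)O)[C@@H](C)O | intermediate
10 | methyl (1S,2R)-5-acetyl-2-hydroxy-2-methylcyclopentane-1-carboxylate (ring carbon 5 open) | COC(=O)[C@H]1C(CC[C@@]1(C)O)C(C)=O | intermediate
11 | methyl (1S,2R)-5-acetyl-2-methyl-2-[(triethylsilyl)oxy]cyclopentane-1-carboxylate (ring carbon 5 open) | COC(=O)[C@H]1C(CC[C@@]1(C)O[Si](CC)(CC)CC)C(C)=O | intermediate
12 | methyl (1S,2R,5R)-5-acetyl-2-methyl-2-[(triethylsilyl)oxy]cyclopentane-1-carboxylate | COC(=O)[C@H]1[C@@H](CC[C@@]1(C)O[Si](CC)(CC)CC)C(C)=O | intermediate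
13 | methyl (1S,2R,5R)-2-methyl-5-(prop-1-en-2-yl)-2-[(triethylsilyl)oxy]cyclopentane-1-carboxylate | COC(=O)[C@H]1[C@@H](CC[C@@]1(C)O[Si](CC)(CC)CC)C(C)=C | intermediate
14 | [(1R,2R,5R)-2-methyl-5-(prop-1-en-2-yl)-2-[(triethylsilyl)oxy]cyclopentyl]methanol | OC[C@H]1[C@@H](CC[C@@]1(C)O[Si](CC)(CC)CC)C(C)=C | intermediate
15 | triethyl{[(1R,2S,3R)-2-(iodomethyl)-1-methyl-3-(prop-1-en-2-yl)cyclopentyl]oxy}silane | IC[C@H]1[C@@H](CC[C@@]1(C)O[Si](CC)(CC)CC)C(C)=C | intermediate
16 | dibenzyl propanedioate (dibenzyl malonate) | O=C(CC(=O)OCc1ccccc1)OCc1ccccc1 | starting material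
17 | dibenzyl 2-{[(1S,2R,5R)-2-methyl-5-(prop-1-en-2-yl)-2-[(triethylsilyl)oxy]cyclopentyl]methyl}propanedioate | O=C(OCc1ccccc1)C(C[C@H]1[C@@H](CC[C@@]1(C)O[Si](CC)(CC)CC)C(C)=C)C(=O)OCc1ccccc1 | intermediate
18 | benzyl (1S,2R,5R,6S,8S)-1,5-dimethyl-9-oxo-5-[(triethylsilyl)oxy]-10-oxatricyclo[6.2.1.0^2,6]undecane-8-carboxylate | O=C(OCc1ccccc1)[C@@]2(C[C@H]3[C@@H](CC[C@@]3(C)O[Si](CC)(CC)CC)[C@@](C)(O4)C2)C4=O | intermediate
19 | (1S,2R,5R,6S,8S)-1,5-dimethyl-9-oxo-5-[(triethylsilyl)oxy]-10-oxatricyclo[6.2.1.0^2,6]undecane-8-carboxylic acid | OC(=O)[C@@]2(C[C@H]3[C@@H](CC[C@@]3(C)O[Si](CC)(CC)CC)[C@@](C)(O4)C2)C4=O | intermediate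
20 | (1S,2R,5R,6S,8S)-8-(1H-imidazole-1-carbonyl)-1,5-dimethyl-5-[(triethylsilyl)oxy]-10-oxatricyclo[6.2.1.0^2,6]undecan-9-one | O=C(n1ccnc1)[C@@]2(C[C@H]3[C@@H](CC[C@@]3(C)O[Si](CC)(CC)CC)[C@@](C)(O4)C2)C4=O | intermediate
21 | 6-methylheptane-2,4-dione | CC(C)CC(=O)CC(C)=O | starting material
22 | 1-[(1S,2R,5R,6S,8S)-1,5-dimethyl-9-oxo-5-[(triethylsilyl)oxy]-10-oxatricyclo[6.2.1.0^2,6]undecan-8-yl]-7-methyloctane-1,3,5-trione | CC(C)CC(=O)CC(=O)CC(=O)[C@@]2(C[C@H]3[C@@H](CC[C@@]3(C)O[Si](CC)(CC)CC)[C@@](C)(O4)C2)C4=O | intermediate (not isolated)
23 | spiro triketone: ring A enolised 13-(3-methylbutanoyl)cyclohexane-10,12,14-trione with C11 unsubstituted, spiro at C1 to the trans-fused ring B/ring C unit; C5 hydroxyl free, C9 triethylsilyl ether; (1S,3S,4R,5S,9R) | CC(C)CC(=O)C1=C(O)C=C(O)[C@@]2(C[C@H]3[C@@H](CC[C@@]3(C)O[Si](CC)(CC)CC)[C@@](C)(O)C2)C1=O | intermediate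
24 | C9 triethylsilyl ether of the target: as 23 with two 3-methylbut-2-enyl groups on C11; (1S,3S,4R,5S,9R) | CC(C)=CCC1(CC=C(C)C)C(=O)[C@@]2(C[C@H]3[C@@H](CC[C@@]3(C)O[Si](CC)(CC)CC)[C@@](C)(O)C2)C(=O)C(C(=O)CC(C)C)=C1O | intermediate
25 | CNP0198642.2: spiro compound with ring A 12-hydroxy-13-(3-methylbutanoyl)-11,11-bis(3-methylbut-2-enyl)cyclohex-12-ene-10,14-dione, ring B/ring C trans-fused, 5,9-dimethyl-5,9-diol; (1S,3S,4R,5S,9R) | CC(C)=CCC1(CC=C(C)C)C(=O)[C@@]2(C[C@H]3[C@@H](CC[C@@]3(C)O)[C@@](C)(O)C2)C(=O)C(C(=O)CC(C)C)=C1O | target

## Step count and least certain steps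

Total step count: 19. Longest linear sequence: 19 steps (1 to 25); 4, 16 and 21 enter as commercial partners.

**Step 5 (key step).** Most likely to go wrong: 1,2-reduction of the methyl ketone before the hindered β,β-disubstituted enoate is reduced; silylation or protonation of the copper enolate before it cyclises; or insufficient facial control, giving ring of the opposite sense. The enoate is the slowest class of acceptor for copper hydride, so the margin over the ketone is not large.

Fallback, from 6 back to 8: the ketone is kept masked, so nothing competes. Conjugate reduction of 6 with the same chiral copper hydride and polymethylhydrosiloxane in the presence of tert-butanol should give methyl (3R)-3-[(1R)-1-{[tert-butyl(dimethyl)silyl]oxy}ethyl]-5-(2-methyl-1,3-dioxolan-2-yl)pentanoate F1. Enolisation with LiN(iPr)2 and Me3SiCl followed by N-bromosuccinimide gives the 2-bromo ester F2. PPTS in wet acetone frees the ketone to give the bromo keto ester F3. SmI2 in THF at −78 °C then effects an intramolecular Reformatsky reaction, in which the chelated samarium enolate adds to the ketone to give 8 with hydroxyl and ester cis and the ester trans to the C4 substituent.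

**Step 17.** Most likely to go wrong: attack of the dianion on the lactone carbonyl instead of the acyl imidazole, which would reverse the sense at C1; closure through an enolate oxygen instead of C13; or a stall at 22 because C14 is a neopentyl carbonyl.

Fallback, from 19 back to 22 and then 23: 19 is converted with 1-chloro-N,N,2-trimethylprop-1-enylamine into the acid chloride F8. This is combined in CH2Cl2 at −78 °C with the neutral dianion equivalent 6-methyl-2,4-bis[(trimethylsilyl)oxy]hepta-1,3-diene F9 (made from 21 with Et3N/Me3SiCl, then LiN(iPr)2/Me3SiCl). F9 acylates at its terminal carbon and does not touch a lactone. After aqueous work-up, 22 is isolated and closed to 23 in a separate step with LiN(SiMe3)2 in THF.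

**Step 14.** Most likely to go wrong: loss of a proton from the C5 cation or its capture by acetic acid instead of by the ester; slow enolisation of the hindered malonate; and acidolysis of the silyl ether in warm acetic acid.

Fallback, from 17 back to 18: iodination of the malonate (NaH, N-iodosuccinimide) gives dibenzyl 2-iodo-2-{[(1S,2R,5R)-2-methyl-5-(prop-1-en-2-yl)-2-[(triethylsilyl)oxy]cyclopentyl]methyl}propanedioate F6. Iodine-atom-transfer cyclisation ((Bu3Sn)2 cat., hν, benzene, 80 °C) gives the tertiary iodide, dibenzyl (3R,3aS,7aR)-7-iodo-3,7-dimethyl-3-[(triethylsilyl)oxy]octahydro-1H-indene-5,5-dicarboxylate F7. On continued heating F7 ionises and is captured by the axial ester to give 18 under neutral conditions.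

**Step 18.** Most likely to go wrong: alkylation on enolate oxygen; a halt after the first prenyl group because the second alkylation creates a quaternary carbon with a hindered, SN2'-prone electrophile; and partial loss of material to mixed products.

Fallback, from 23 back to 24: the same polyanion is alkylated twice with the smaller and more reactive allyl bromide to give the 11,11-diallyl compound F10. Both allyl groups are then converted into prenyl groups by cross-metathesis with 2-methylbut-2-ene and the second-generation Grubbs catalyst in CH2Cl2 at 40 °C.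

**Step 13.** Most likely to go wrong: slow substitution at the β-branched iodide with competing E2 elimination to the exocyclic alkene.

Fallback, from 14 back to 17: Dess–Martin oxidation of 14 gives (1S,2R,5R)-2-methyl-5-(prop-1-en-2-yl)-2-[(triethylsilyl)oxy]cyclopentane-1-carbaldehyde F4. Knoevenagel condensation with 16 (TiCl4, pyridine, THF, 0 °C) gives the alkylidene malonate F5. Conjugate reduction with NaBH4 in THF/EtOH at 0 °C gives 17.

## Further compounds

F1 | step 5 | methyl (3R)-3-[(1R)-1-{[tert-butyl(dimethyl)silyl]oxy}ethyl]-5-(2-methyl-1,3-dioxolan-2-yl)pentanoate | COC(=O)C[C@@H](CCC1(C)OCCO1)[C@@H](C)O[Si](C)(C)C(C)(C)C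
F2 | step 5 | methyl (3S)-2-bromo-3-[(1R)-1-{[tert-butyl(dimethyl)silyl]oxy}ethyl]-5-(2-methyl-1,3-dioxolan-2-yl)pentanoate (C2 either configuration) | COC(=O)C(Br)[C@@H](CCC1(C)OCCO1)[C@@H](C)O[Si](C)(C)C(C)(C)C
F3 | step 5 | methyl (3S)-2-bromo-3-[(1R)-1-{[tert-butyl(dimethyl)silyl]oxy}ethyl]-6-oxoheptanoate (C2 either configuration) | COC(=O)C(Br)[C@@H](CCC(C)=O)[C@@H](C)O[Si](C)(C)C(C)(C)C
F4 | step 13 | (1S,2R,5R)-2-methyl-5-(prop-1-en-2-yl)-2-[(triethylsilyl)oxy]cyclopentane-1-carbaldehyde | O=C[C@H]1[C@@H](CC[C@@]1(C)O[Si](CC)(CC)CC)C(C)=C
F5 | step 13 | dibenzyl 2-{[(1S,2R,5R)-2-methyl-5-(prop-1-en-2-yl)-2-[(triethylsilyl)oxy]cyclopentyl]methylidene}propanedioate | O=C(OCc1ccccc1)C(=C[C@H]1[C@@H](CC[C@@]1(C)O[Si](CC)(CC)CC)C(C)=C)C(=O)OCc1ccccc1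
F6 | step 14 | dibenzyl 2-iodo-2-{[(1S,2R,5R)-2-methyl-5-(prop-1-en-2-yl)-2-[(triethylsilyl)oxy]cyclopentyl]methyl}propanedioate | O=C(OCc1ccccc1)C(I)(C[C@H]1[C@@H](CC[C@@]1(C)O[Si](CC)(CC)CC)C(C)=C)C(=O)OCc1ccccc1
F7 | step 14 | dibenzyl (3R,3aS,7aR)-7-iodo-3,7-dimethyl-3-[(triethylsilyl)oxy]octahydro-1H-indene-5,5-dicarboxylate (C7 either configuration) | O=C(OCc1ccccc1)C2(C[C@H]3[C@@H](CC[C@@]3(C)O[Si](CC)(CC)CC)C(C)(I)C2)C(=O)OCc1ccccc1
F8 | step 17 | (1S,2R,5R,6S,8R)-1,5-dimethyl-9-oxo-5-[(triethylsilyl)oxy]-10-oxatricyclo[6.2.1.0^2,6]undecane-8-carbonyl chloride | O=C(Cl)[C@@]2(C[C@H]3[C@@H](CC[C@@]3(C)O[Si](CC)(CC)CC)[C@@](C)(O4)C2)C4=O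
F9 | step 17 | 6-methyl-2,4-bis[(trimethylsilyl)oxy]hepta-1,3-diene | C=C(O[Si](C)(C)C)C=C(CC(C)C)O[Si](C)(C)C
F10 | step 18 | 11,11-diallyl analogue of 24 (two prop-2-enyl groups on C11; C9 triethylsilyl ether) | C=CCC1(CC=C)C(=O)[C@@]2(C[C@H]3[C@@H](CC[C@@]3(C)O[Si](CC)(CC)CC)[C@@](C)(O)C2)C(=O)C(C(=O)CC(C)C)=C1O
A1 | alternative 1 | symmetric spiro trione: ring A cyclohexane-1,3,5-trione with C11 and C13 unsubstituted, C5 and C9 carbinols free | O=C1CC(=O)CC(=O)C12C[C@H]3[C@@H](CC[C@@]3(C)O)[C@@](C)(O)C2
A2 | alternative 1 | the target lacking its 3-methylbutanoyl group | CC(C)=CCC1(CC=C(C)C)C(=O)[C@@]2(C[C@H]3[C@@H](CC[C@@]3(C)O)[C@@](C)(O)C2)C(=O)C=C1O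
A3 | alternative 2 | dimethyl 2-{[(1S,2R,5R)-2-methyl-5-(prop-1-en-2-yl)-2-[(triethylsilyl)oxy]cyclopentyl]methyl}propanedioate | COC(=O)C(C[C@H]1[C@@H](CC[C@@]1(C)O[Si](CC)(CC)CC)C(C)=C)C(=O)OC
A4 | alternative 2 | methyl (1S,2R,5R,6S,8S)-1,5-dimethyl-9-oxo-5-[(triethylsilyl)oxy]-10-oxatricyclo[6.2.1.0^2,6]undecane-8-carboxylate | COC(=O)[C@@]2(C[C@H]3[C@@H](CC[C@@]3(C)O[Si](CC)(CC)CC)[C@@](C)(O4)C2)C4=O
A5 | alternative 3 | spiro acylphloroglucinol lacking the two prenyl groups, C9 triethylsilyl ether (identical with 23) | CC(C)CC(=O)C1=C(O)C=C(O)[C@@]2(C[C@H]3[C@@H](CC[C@@]3(C)O[Si](CC)(CC)CC)[C@@](C)(O)C2)C1=O
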